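Compound numbers used throughout: 1 3,4,5-trihydroxybenzaldehyde; 2 benzyl bromide; 3 3,4,5-tris(benzyloxy)benzaldehyde; 4 dimethyl (1-diazo-2-oxopropyl)phosphonate; 5 1,2,3-tris(benzyloxy)-5-ethynylbenzene; 6 2,4,6-trihydroxybenzaldehyde; 7 2,4-bis(benzyloxy)-6-hydroxybenzaldehyde; 8 1-bromo-3-methylbut-2-ene; 9 2,4-bis(benzyloxy)-6-(3-methylbut-2-enyloxy)benzaldehyde; 10 lithium acetylide of 5 (not isolated); 11 racemic propargylic alcohol; 12 ynone; 13 3-prenylflavone pentabenzyl ether; 14 asplenetin.

## Analysis of the target

Asplenetin (14) is a flavone: a benzene ring A fused to a 4-pyranone ring C, with hydroxyl groups at C5 and C7, a 3,4,5-trihydroxyphenyl ring B on C2 and a saturated 3-methylbutyl chain (C1'' to C4'', methyl branch on C3'') on C3. It has no stereocentre and no stereogenic double bond, so the problem is one of connectivity and of handling five phenols. The free pyrogallol of ring B is oxidised easily by air, above all in base, and ring A is a phloroglucinol nucleus whose C6 and C8 are far better carbon nucleophiles than C3, so a late alkylation of a finished flavone would go to the wrong ring. C3 is also a fully substituted carbon squeezed between the C4 carbonyl and ring B, which slows the classical flavone condensations when the chain is carried along. The difficulty is thus to place a branched five-carbon chain on C3 regiospecifically and to unveil five phenols at the end without strong Lewis acids. Two observations open the structure: the chain is a prenyl group that has taken up two hydrogens, and the O1–C2=C3 segment of ring C is the enol ether formed when the ring A oxygen O1 adds across the C2≡C3 triple bond of an aryl ynone. A prenyl group parked as an ether on O1 can therefore serve twice: its removal releases the nucleophile, and the same event can deliver it to C3 as the chain.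

## Retrosynthetic reasoning

14 to 13. The last operation is planned as a hydrogenation. Going backwards, the C2''–C3'' bond of the chain regains its double bond and the five phenolic O–H bonds become O–benzyl bonds, which gives 13. Benzyl is preferred to methyl because the pyrogallol ring then never meets a strong Lewis acid, and the oxidation-prone pentaphenol appears only in the last flask. The forward reaction must saturate a trisubstituted alkene and cleave five aryl benzyl ethers while leaving the tetrasubstituted C2=C3 bond of the pyranone alone.

13 to 12. Two bonds are cut together: O1–C2 and C3–C1''. This returns ring C to an open ynone and puts the prenyl group back on the ring A oxygen, giving 12. The cut is made here because it removes the hardest feature, the fully substituted C3 with its chain, in the same stroke as the ring. It also leaves a precursor made only of an ether, a ketone and an alkyne. The forward reaction has to ionise the allylic ether with a zerovalent palladium catalyst, close the ring through oxygen at the alkyne carbon bearing ring B, and join C3 to the unsubstituted end of the prenyl unit.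

12 to 9 and 5. The C4–C3 bond between carbonyl carbon and alkyne carbon is cut, after adjusting the ketone to the alcohol 11. This divides the molecule into two aromatic halves of similar size, aldehyde 9 and alkyne 5, which meet through the lithium acetylide 10. Cutting the C2–C1' bond instead would call for a terminal ynone, which is prone to polymerise. The forward steps are a 1,2-addition and a mild oxidation of a doubly activated alcohol.

9 to 7, 8, 6 and 2. Three aryl ether O–C bonds are cut. The order is set by the substrate: in 6 the para hydroxyl and one ortho hydroxyl are alkylated by 2 first, and the last ortho hydroxyl stays hydrogen-bonded to the aldehyde in 7. That position is exactly where the prenyl group from 8 is needed.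

5 to 3, 4, 1 and 2. The alkyne C≡C is traced to the aldehyde carbon of 3 by a one-carbon homologation with 4. Compound 3 comes from 1 by three O-benzylations with 2. Entering ring B at the aldehyde oxidation level avoids any redox adjustment before the homologation.

## Alternatives that were turned down

Alternative 1: Ring A is attached as an aryne, cutting O1–C8a and C4–C4a. Fluoride releases the aryne from 3,5-dimethoxy-2-(trimethylsilyl)phenyl trifluoromethanesulfonate A1 in the presence of (E)-5-methyl-2-[(3,4,5-trimethoxyphenyl)methylidene]hexanoic acid A2. The carboxylate of A2 adds to the aryne, the aryl anion attacks the acyl carbon, and the hydroxyaryl enone (E)-1-(2-hydroxy-4,6-dimethoxyphenyl)-5-methyl-2-[(3,4,5-trimethoxyphenyl)methylidene]hexan-1-one A3 results.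
- For: the route is convergent and the chain is saturated and in place from the start, so no linear or branched question arises. The methoxy group next to the triple bond directs oxygen to the distal carbon, which is the orientation A3 needs. On these points it is at least as secure as the chosen key step.
- Against: the key step closes no ring. Ring C must still be made from A3 by oxidative closure of an α-branched, trisubstituted enone, which is a slow substrate class. The acidic proton of A2 can quench the aryl anion before acyl transfer. A1 needs several steps of its own. Five methyl ethers must finally be cleaved with a boron trihalide on a molecule that ends as a pyrogallol.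
- Comparison: the chosen route forms ring C and the C3–chain bond in one catalytic step from 12 and finishes with a neutral hydrogenation. After A3, two demanding operations remain.

Alternative 2: Ring C is assembled by cutting C4–C4a and O1–C2. Benzene-1,3,5-triol A4 and racemic ethyl 5-methyl-2-(3,4,5-trimethoxybenzoyl)hexanoate A5 are heated together without catalyst to give 5,7-dihydroxy-3-(3-methylbutyl)-2-(3,4,5-trimethoxyphenyl)chromen-4-one A6.
- For: this is clearly the shortest plan, about three or four steps in all, since A6 already has the whole skeleton. The symmetry of A4 removes any ring A regiochemistry, and the 5- and 7-hydroxyls of A6 are free from the outset. On step economy it is stronger than the chosen route.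
- Against: the condensation that gives A6 needs temperatures well above 200 °C. The α-branch of A5 hinders both carbonyls. Closure in the opposite sense, to a coumarin-type lactone, and thermal breakdown of A5 compete directly with the desired mode. The three methyl ethers on ring B of A6 still need a Lewis acid.
- Comparison: the chosen route offers unambiguous connectivity, because the carbon skeleton of 12 fixes which carbon becomes C2 and which C4, whereas the formation of A6 depends on which carbonyl of A5 the ring carbon of A4 attacks. It also runs at mild temperatures and ends without a Lewis acid.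

Alternative 3: Ring B is built last, cutting C1'–C2' and C5'–C6'. 3,4-Dimethoxyfuran A8 adds across the alkyne of 2-ethynyl-5,7-dimethoxy-3-(3-methylbutyl)chromen-4-one A7. A Lewis acid then opens the oxygen bridge to give the phenol 2-(3-hydroxy-4,5-dimethoxyphenyl)-5,7-dimethoxy-3-(3-methylbutyl)chromen-4-one A9.
- For: cycloaddition followed by aromatisation to A9 is a known type of sequence, so its mechanism is less uncertain than that of the chosen key step. The chain is installed earlier by ordinary chemistry.
- Against: the effort goes into the one ring that can be bought fully oxygenated. A7 already contains ring C, the C3 chain and an extra alkyne, so the real problems are moved upstream unsolved. Furan cycloadditions are reversible, and A8 is electron-rich and labile. The direction in which the bridge opens decides whether A9 or its 2'-hydroxy isomer forms. The four methyl ethers of A9 remain to be cleaved.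
- Comparison: this would be the longest route, and the key step that gives A9 adds nothing at C3. The chosen route spends its key step where the target is hard.

Key step: step 7

Remark on the chemistry: ring B enters at the aldehyde oxidation level (1 is sold as its monohydrate, 4 as a solution in acetonitrile), so no reduction or oxidation is needed before the alkyne is made.

## Route

Step 1
Reactants: 1 3,4,5-trihydroxybenzaldehyde; 2 benzyl bromide
Product: 3 3,4,5-tris(benzyloxy)benzaldehyde
Conditions: BnBr (3.5 equiv), K2CO3, DMF, 60 °C, N2
Reagents that add atoms: benzyl bromide, BrCc1ccccc1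
Why: Williamson ether synthesis on three phenoxides; exclusion of air protects the pyrogallol until it is fully alkylated.

Step 2
Reactants: 3 3,4,5-tris(benzyloxy)benzaldehyde; 4 dimethyl (1-diazo-2-oxopropyl)phosphonate
Product: 5 1,2,3-tris(benzyloxy)-5-ethynylbenzene
Conditions: 4, K2CO3, MeOH/THF, 0 °C to rt
Reagents that add atoms: dimethyl (1-diazo-2-oxopropyl)phosphonate, CC(=O)C(=[N+]=[N-])P(=O)(OC)OC
Why: Ohira–Bestmann (Seyferth–Gilbert) homologation; the aldehyde cannot enolise and the benzyl ethers are inert to methanolic carbonate.

Step 3
Reactants: 6 2,4,6-trihydroxybenzaldehyde; 2 benzyl bromide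
Product: 7 2,4-bis(benzyloxy)-6-hydroxybenzaldehyde
Conditions: BnBr (2.05 equiv), K2CO3 (2.2 equiv), DMF, 0 °C to rt
Reagents that add atoms: benzyl bromide, BrCc1ccccc1
Why: Williamson ether synthesis limited by stoichiometry; the para hydroxyl and one ortho hydroxyl react first, and the remaining ortho hydroxyl is held back by its hydrogen bond to the aldehyde.

Step 4
Reactants: 7 2,4-bis(benzyloxy)-6-hydroxybenzaldehyde; 8 1-bromo-3-methylbut-2-ene
Product: 9 2,4-bis(benzyloxy)-6-(3-methylbut-2-enyloxy)benzaldehyde
Conditions: prenyl bromide (1.5 equiv), K2CO3, DMF, rt to 50 °C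
Reagents that add atoms: 1-bromo-3-methylbut-2-ene, CC(C)=CCBr
Why: Williamson O-alkylation by direct displacement at the primary allylic bromide; with carbonate in a dipolar aprotic solvent the phenoxide reacts at oxygen, not at ring carbon.

Step 5
Reactants: 5 1,2,3-tris(benzyloxy)-5-ethynylbenzene; 9 2,4-bis(benzyloxy)-6-(3-methylbut-2-enyloxy)benzaldehyde
Product: 11 1-[2,4-bis(benzyloxy)-6-(3-methylbut-2-enyloxy)phenyl]-3-[3,4,5-tris(benzyloxy)phenyl]prop-2-yn-1-ol (racemic), via lithium arylacetylide 10 (not isolated)
Conditions: n-BuLi, THF, −78 °C; then 9, −78 to 0 °C; H2O quench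
Reagents that add atoms: none
Why: 1,2-addition of a lithium acetylide to an aldehyde that cannot enolise; the carbinol centre is formed racemic and is erased in step 6, and the neutral quench avoids ionising the electron-rich carbinol.

Step 6
Reactants: 11 1-[2,4-bis(benzyloxy)-6-(3-methylbut-2-enyloxy)phenyl]-3-[3,4,5-tris(benzyloxy)phenyl]prop-2-yn-1-ol
Product: 12 1-[2,4-bis(benzyloxy)-6-(3-methylbut-2-enyloxy)phenyl]-3-[3,4,5-tris(benzyloxy)phenyl]prop-2-yn-1-one
Conditions: MnO2 (excess), CH2Cl2, rt
Reagents that add atoms: none
Why: manganese dioxide oxidation of an alcohol that is both benzylic and propargylic; the medium is neutral, so the prenyl and benzyl ethers are untouched.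

Step 7
Reactants: 12 1-[2,4-bis(benzyloxy)-6-(3-methylbut-2-enyloxy)phenyl]-3-[3,4,5-tris(benzyloxy)phenyl]prop-2-yn-1-one
Product: 13 5,7-bis(benzyloxy)-3-(3-methylbut-2-enyl)-2-[3,4,5-tris(benzyloxy)phenyl]chromen-4-one
Conditions: Pd(PPh3)4 (5 mol %), THF (dry, degassed), 60 °C
Reagents that add atoms: none
Why: Proposed new method: zerovalent palladium should ionise the aryl prenyl ether of 12, whose aryloxide is a good leaving group because the ortho ynone carbonyl makes it a vinylogous carboxylate, to a phenoxide and a cationic prenyl complex of divalent palladium. The phenoxide oxygen then adds to the alkyne carbon that carries ring B, most plausibly anti to the cationic metal held on the triple bond, so that C3 becomes a palladium-bound vinyl carbon and not a free in-plane carbanion that the C4 carbonyl could not stabilise; reductive elimination joins C3 to the CH2 terminus of the prenyl ligand and returns zerovalent palladium. The closest known reaction types are the zerovalent-palladium-catalysed conversion of 2-alkynylphenyl allyl ethers into 3-allylbenzofurans with oxygen-to-carbon allyl transfer and the phenoxide closure of 2-hydroxyaryl ynones to flavones in aprotic media. Ring C closes in the 6-endo-dig mode, O1–C2 and C3–C1'' are the two bonds formed, and no stereocentre arises. Three selectivities are needed. 6-endo has to win over 5-exo (aurone) closure, which the polarisation of the ynone towards its aryl-bearing carbon and the absence of any proton source that could trap a 5-exo adduct should secure. Linear has to win over branched prenyl transfer, which follows from bond formation at the unhindered CH2 end of the 1,1-dimethylallyl ligand and from the crowding at C3 between the C4 carbonyl and ring B. Capture at C3 has to win over capture at oxygen or at ring A carbon, where return to oxygen only regenerates an ionisable ether and the acyl group drains carbon nucleophilicity from ring A.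

Step 8
Reactants: 13 5,7-bis(benzyloxy)-3-(3-methylbut-2-enyl)-2-[3,4,5-tris(benzyloxy)phenyl]chromen-4-one
Product: 14 asplenetin, 5,7-dihydroxy-3-(3-methylbutyl)-2-(3,4,5-trihydroxyphenyl)chromen-4-one
Conditions: H2 (1 atm), 10% Pd/C, THF/MeOH, rt; filtration and concentration under N2
Reagents that add atoms: none
Why: heterogeneous catalytic hydrogenation saturates the trisubstituted alkene and hydrogenolyses the five aryl benzyl ethers in one operation; the C2=C3 bond is tetrasubstituted and part of a vinylogous ester, so it should survive at atmospheric pressure.

## Compound list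

1 | 3,4,5-trihydroxybenzaldehyde | O=Cc1cc(O)c(O)c(O)c1 | starting material
2 | benzyl bromide | BrCc1ccccc1 | starting material
3 | 3,4,5-tris(benzyloxy)benzaldehyde | O=Cc1cc(OCc2ccccc2)c(OCc2ccccc2)c(OCc2ccccc2)c1 | intermediate
4 | dimethyl (1-diazo-2-oxopropyl)phosphonate | CC(=O)C(=[N+]=[N-])P(=O)(OC)OC | starting material
5 | 1,2,3-tris(benzyloxy)-5-ethynylbenzene | C#Cc1cc(OCc2ccccc2)c(OCc2ccccc2)c(OCc2ccccc2)c1 | intermediate
6 | 2,4,6-trihydroxybenzaldehyde | O=Cc1c(O)cc(O)cc1O | starting material
7 | 2,4-bis(benzyloxy)-6-hydroxybenzaldehyde | O=Cc1c(O)cc(OCc2ccccc2)cc1OCc1ccccc1 | intermediate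
8 | 1-bromo-3-methylbut-2-ene | CC(C)=CCBr | starting material
9 | 2,4-bis(benzyloxy)-6-(3-methylbut-2-enyloxy)benzaldehyde | CC(C)=CCOc1cc(OCc2ccccc2)cc(OCc2ccccc2)c1C=O | intermediate
10 | lithium [3,4,5-tris(benzyloxy)phenyl]acetylide | [Li]C#Cc1cc(OCc2ccccc2)c(OCc2ccccc2)c(OCc2ccccc2)c1 | intermediate (not isolated)
11 | 1-[2,4-bis(benzyloxy)-6-(3-methylbut-2-enyloxy)phenyl]-3-[3,4,5-tris(benzyloxy)phenyl]prop-2-yn-1-ol (racemic) | CC(C)=CCOc1cc(OCc2ccccc2)cc(OCc2ccccc2)c1C(O)C#Cc1cc(OCc2ccccc2)c(OCc2ccccc2)c(OCc2ccccc2)c1 | intermediate
12 | 1-[2,4-bis(benzyloxy)-6-(3-methylbut-2-enyloxy)phenyl]-3-[3,4,5-tris(benzyloxy)phenyl]prop-2-yn-1-one | CC(C)=CCOc1cc(OCc2ccccc2)cc(OCc2ccccc2)c1C(=O)C#Cc1cc(OCc2ccccc2)c(OCc2ccccc2)c(OCc2ccccc2)c1 | intermediate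
13 | 5,7-bis(benzyloxy)-3-(3-methylbut-2-enyl)-2-[3,4,5-tris(benzyloxy)phenyl]chromen-4-one | CC(C)=CCc1c(-c2cc(OCc3ccccc3)c(OCc3ccccc3)c(OCc3ccccc3)c2)oc2cc(OCc3ccccc3)cc(OCc3ccccc3)c2c1=O | intermediate
14 | asplenetin, 5,7-dihydroxy-3-(3-methylbutyl)-2-(3,4,5-trihydroxyphenyl)chromen-4-one | CC(C)CCc1c(-c2cc(O)c(O)c(O)c2)oc2cc(O)cc(O)c2c1=O | target

## Step count and risk

Total step count: 8. Longest linear sequence: 6 steps (steps 3, 4, 5, 6, 7, 8 from 6; the branch from 1 through steps 1, 2, 5, 6, 7, 8 is equally long).

Step 7 (key step, proposed new method).
- What may go wrong: the most likely failure is that capture at C3 is outrun after ionisation. C3 may be protonated by traces of water while the prenyl ligand is lost by β-hydride elimination, or the prenyl cation may be taken up by ring A carbon. Slower ionisation than with a plain allyl ether is also possible, since the ynone can tie up zerovalent palladium and free PPh3 can add reversibly to the ynone. Leakage into branched transfer or 5-exo closure is a further possibility.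
- Fallback: the tandem event is given up and the chain is installed by cross-coupling with known chemistry. It sets out from 12. Pd(PPh3)4 with excess morpholine in THF should remove the prenyl group (palladium-catalysed deallylation with an amine acceptor). The amine also adds reversibly to the ynone and steers the liberated phenol into 6-endo closure, giving 5,7-bis(benzyloxy)-2-[3,4,5-tris(benzyloxy)phenyl]chromen-4-one F1. Deprotonation of F1 at C3 with LiN(i-Pr)2 in THF at −78 °C and quenching with iodine should give 5,7-bis(benzyloxy)-3-iodo-2-[3,4,5-tris(benzyloxy)phenyl]chromen-4-one F2. The base-mediated route is chosen because electrophilic iodination would attack C6 or C8. Negishi coupling of F2 with commercial (3-methylbutyl)zinc bromide and PdCl2(dppf) in THF should give 5,7-bis(benzyloxy)-3-(3-methylbutyl)-2-[3,4,5-tris(benzyloxy)phenyl]chromen-4-one F3. Hydrogenolysis of F3 under the conditions of step 8 comes back to the route at 14.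

Step 8.
- What may go wrong: the alkene should reduce quickly, but the five hydrogenolyses run at different rates. Partly debenzylated, poorly soluble intermediates may deposit on the catalyst, and prolonged exposure invites reduction of the pyranone C2=C3 bond. The free pyrogallol may also oxidise during isolation.
- Fallback: the two tasks are separated, setting out from 13. Hydrogenation over 10% Pd/C in the presence of 2,2'-bipyridyl, a nitrogen base that suppresses hydrogenolysis of aryl benzyl ethers but not alkene reduction, should give the saturated pentabenzyl ether 5,7-bis(benzyloxy)-3-(3-methylbutyl)-2-[3,4,5-tris(benzyloxy)phenyl]chromen-4-one F3 (the compound also reached in the fallback to step 7). BCl3 with pentamethylbenzene as cation trap in CH2Cl2 at −78 °C, followed by a methanol quench, should then remove the five benzyl groups and come back to the route at 14.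

Step 3.
- What may go wrong: the selectivity rests only on a hydrogen bond, so over-alkylation of the third hydroxyl and carbon-benzylation of the phloroglucinol nucleus may erode the amount of 7.
- Fallback: selective protection is replaced by selective deprotection, setting out from 6. Excess benzyl bromide 2 with K2CO3 in DMF at 60 °C should give 2,4,6-tris(benzyloxy)benzaldehyde F4. MgBr2·OEt2 in toluene/diethyl ether under reflux should then remove one ortho benzyl group through a six-membered magnesium chelate with the aldehyde, coming back to the route at 7.

Step 6 (together with step 5).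
- What may go wrong: the carbinol 11 carries a 2,4,6-trialkoxyphenyl group that strongly stabilises the propargylic cation. Ionisation on silica or by traces of acid may lead to ether formation or rearrangement before the oxidation is complete.
- Fallback: the carbinol is avoided altogether, setting out from 9. Pinnick oxidation (NaClO2, NaH2PO4, large excess of 2-methylbut-2-ene, t-BuOH/H2O) should give 2,4-bis(benzyloxy)-6-(3-methylbut-2-enyloxy)benzoic acid F5. Carbodiimide coupling with N,O-dimethylhydroxylamine hydrochloride in CH2Cl2 should give 2,4-bis(benzyloxy)-N-methoxy-N-methyl-6-(3-methylbut-2-enyloxy)benzamide F6. Addition of the acetylide 10 to F6 in THF at −78 to 0 °C should deliver the ketone directly, coming back to the route at 12.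

## Further compounds

F1 | step 7 | 5,7-bis(benzyloxy)-2-[3,4,5-tris(benzyloxy)phenyl]chromen-4-one | O=c1cc(-c2cc(OCc3ccccc3)c(OCc3ccccc3)c(OCc3ccccc3)c2)oc2cc(OCc3ccccc3)cc(OCc3ccccc3)c12
F2 | step 7 | 5,7-bis(benzyloxy)-3-iodo-2-[3,4,5-tris(benzyloxy)phenyl]chromen-4-one | O=c1c(I)c(-c2cc(OCc3ccccc3)c(OCc3ccccc3)c(OCc3ccccc3)c2)oc2cc(OCc3ccccc3)cc(OCc3ccccc3)c12
F3 | step 7 | 5,7-bis(benzyloxy)-3-(3-methylbutyl)-2-[3,4,5-tris(benzyloxy)phenyl]chromen-4-one | CC(C)CCc1c(-c2cc(OCc3ccccc3)c(OCc3ccccc3)c(OCc3ccccc3)c2)oc2cc(OCc3ccccc3)cc(OCc3ccccc3)c2c1=O
F4 | step 3 | 2,4,6-tris(benzyloxy)benzaldehyde | O=Cc1c(OCc2ccccc2)cc(OCc2ccccc2)cc1OCc1ccccc1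
F5 | step 6 | 2,4-bis(benzyloxy)-6-(3-methylbut-2-enyloxy)benzoic acid | CC(C)=CCOc1cc(OCc2ccccc2)cc(OCc2ccccc2)c1C(=O)O
F6 | step 6 | 2,4-bis(benzyloxy)-N-methoxy-N-methyl-6-(3-methylbut-2-enyloxy)benzamide | CC(C)=CCOc1cc(OCc2ccccc2)cc(OCc2ccccc2)c1C(=O)N(C)OC
A1 | alternative 1 | 3,5-dimethoxy-2-(trimethylsilyl)phenyl trifluoromethanesulfonate | COc1cc(OC)c([Si](C)(C)C)c(OS(=O)(=O)C(F)(F)F)c1
A2 | alternative 1 | (E)-5-methyl-2-[(3,4,5-trimethoxyphenyl)methylidene]hexanoic acid | CC(C)CC/C(=C\c1cc(OC)c(OC)c(OC)c1)C(=O)O
A3 | alternative 1 | (E)-1-(2-hydroxy-4,6-dimethoxyphenyl)-5-methyl-2-[(3,4,5-trimethoxyphenyl)methylidene]hexan-1-one | CC(C)CC/C(=C\c1cc(OC)c(OC)c(OC)c1)C(=O)c1c(O)cc(OC)cc1OC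
A4 | alternative 2 | benzene-1,3,5-triol (phloroglucinol) | Oc1cc(O)cc(O)c1
A5 | alternative 2 | ethyl 5-methyl-2-(3,4,5-trimethoxybenzoyl)hexanoate (racemic) | CCOC(=O)C(CCC(C)C)C(=O)c1cc(OC)c(OC)c(OC)c1
A6 | alternative 2 | 5,7-dihydroxy-3-(3-methylbutyl)-2-(3,4,5-trimethoxyphenyl)chromen-4-one | CC(C)CCc1c(-c2cc(OC)c(OC)c(OC)c2)oc2cc(O)cc(O)c2c1=O
A7 | alternative 3 | 2-ethynyl-5,7-dimethoxy-3-(3-methylbutyl)chromen-4-one | CC(C)CCc1c(C#C)oc2cc(OC)cc(OC)c2c1=O
A8 | alternative 3 | 3,4-dimethoxyfuran | COc1cocc1OC
A9 | alternative 3 | 2-(3-hydroxy-4,5-dimethoxyphenyl)-5,7-dimethoxy-3-(3-methylbutyl)chromen-4-one | CC(C)CCc1c(-c2cc(O)c(OC)c(OC)c2)oc2cc(OC)cc(OC)c2c1=O
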